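**Plan**

- Retrosynthetic cuts, in order: the ethyl ester; the C8–prenyl bond (dearomatising allylation); the O1–C(Me)2 bond of the pyran, traced back to a 2‑isopropenyl‑2,3‑dihydrofuran that holds one ring carbon fewer; the aryl C–CH2 bond to the side chain (Negishi coupling); the CH–CH2 bond of the side chain (auxiliary alkylation); the aryl–acyl bond.
- Forward order of rings: the benzene ring is bought (phloroglucinol); a dihydrofuran is closed on its prenyl group (5‑exo); after the side chain is coupled, the dihydrofuran is expanded to the 2,2‑dimethyl‑2H‑pyran; the benzene ring is dearomatised last by C‑prenylation at C8.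
- Stereochemistry: the acyl centre is bought as (2R)‑2‑methylbutanoic acid; the side‑chain CH is set by an oxazolidinone auxiliary; the quaternary C8 is set by a chiral ligand on palladium.
- Feature that makes the key event possible (benzofuran numbering): the allylic aryl‑ether bond O1–C2 of the dihydrofuran, with O1 para to the ketone (a good phenoxide leaving group), the benzylic C3 hydrogens beside it, and O4 and O6 capped as acetates so that only O1 can take the allyl unit back.
- The dihydrofuran C2 centre is a helper that the key step erases.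

Key step: step 11

Remark: ethyl (2E)‑4‑bromo‑2‑methylbut‑2‑enoate and (2R)‑2‑methylbutanoic acid are taken as catalogue reagents, and the C‑2 centre of the dihydrofuran helper ring is carried as both epimers because step 11 destroys it.

**Route**

Step 1
Reactants: 1 (4S)-4-benzyl-1,3-oxazolidin-2-one; 2 3-methylbut-2-enoyl chloride
Product: 3 (4S)-4-benzyl-3-(3-methylbut-2-enoyl)-1,3-oxazolidin-2-one
Conditions: n-BuLi, THF, −78 °C; then 2, −78 → 0 °C
Reagents that add atoms: none
Why: N-acylation of the lithiated oxazolidinone by an acid chloride is the standard way to load the auxiliary and creates no stereocentre.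

Step 2
Reactants: 3; 4 ethyl (2E)-4-bromo-2-methylbut-2-enoate
Product: 6 ethyl (2E,5S)-5-{[(4S)-4-benzyl-2-oxo-1,3-oxazolidin-3-yl]carbonyl}-2,6-dimethylhepta-2,6-dienoate, via sodium dienolate 5 (not isolated)
Conditions: NaHMDS, THF, −78 °C; then 4, −78 → −40 °C
Reagents that add atoms: none
Why: Deconjugative auxiliary-controlled alkylation (Evans type), in which γ-deprotonation gives the chelated Z-dienolate and the allylic bromide is attacked in an SN2 reaction at the α-carbon on the face away from the benzyl group, so that C-5 should be formed S while the E-enoate is carried in unchanged.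

Step 3
Reactants: 6
Product: 7 ethyl (2E,5S)-5-(hydroxymethyl)-2,6-dimethylhepta-2,6-dienoate
Conditions: NaBH4, THF/H2O, 0 °C → rt
Reagents that add atoms: none
Why: Reductive cleavage of an N-acyl oxazolidinone by NaBH4 in wet THF gives the primary alcohol and returns the auxiliary, and it should leave the conjugated ethyl ester and the adjacent stereocentre untouched.

Step 4
Reactants: 7
Product: 8 ethyl (2E,5S)-5-(iodomethyl)-2,6-dimethylhepta-2,6-dienoate
Conditions: I2, PPh3, imidazole, CH2Cl2, 0 °C
Reagents that add atoms: iodine, II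
Why: Appel-type iodination of a primary alcohol runs through the alkoxyphosphonium salt and does not involve the neighbouring stereocentre or the alkenes.

Step 5
Reactants: 9 (2R)-2-methylbutanoic acid; 10 phloroglucinol (benzene-1,3,5-triol)
Product: 12 (2R)-2-methyl-1-(2,4,6-trihydroxyphenyl)butan-1-one, via acid chloride 11 (not isolated)
Conditions: (COCl)2, DMF (cat.), CH2Cl2, 0 °C → rt; then 10, AlCl3, PhNO2/CH2Cl2, 0 °C → rt
Reagents that add atoms: none
Why: Friedel–Crafts C-acylation of phloroglucinol is the standard entry to acylphloroglucinols, and a short reaction time at or below room temperature should keep the bought α-stereocentre from enolising on the aluminium-bound ketone.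

Step 6
Reactants: 12; 13 1-bromo-3-methylbut-2-ene (prenyl bromide)
Product: 14 (2R)-2-methyl-1-[2,4,6-trihydroxy-3-(3-methylbut-2-en-1-yl)phenyl]butan-1-one
Conditions: 13 (1.0 equiv), 10 % aq. KOH, 0 °C
Reagents that add atoms: none
Why: C-prenylation of the phloroglucinolate in water is the classical route to mono-prenylated acylphloroglucinols, the two free ring positions being equivalent and the di-prenylated by-product being removable by chromatography.

Step 7
Reactants: 14
Product: 15 (2R)-1-[4,6-dihydroxy-2-(prop-1-en-2-yl)-2,3-dihydro-1-benzofuran-5-yl]-2-methylbutan-1-one (both C-2 epimers)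
Conditions: Pd(OAc)2 (10 mol %), Cu(OAc)2 (20 mol %), O2 (1 atm), MeOH/H2O, 35 °C
Reagents that add atoms: none
Why: Wacker-type oxidative cyclisation of an ortho-prenyl phenol, in which the most acidic, non-chelated para-hydroxyl binds divalent palladium, 5-exo oxypalladation places the metal on the tertiary carbon and β-hydride elimination towards a methyl group gives the 2-isopropenyl-2,3-dihydrofuran, whose C-2 centre is formed without control because the key step erases it.

Step 8
Reactants: 15
Product: 16 (2R)-1-[4,6-dihydroxy-7-iodo-2-(prop-1-en-2-yl)-2,3-dihydro-1-benzofuran-5-yl]-2-methylbutan-1-one (both C-2 epimers)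
Conditions: NIS (1.05 equiv), MeCN, −20 → 0 °C, dark
Reagents that add atoms: N-iodosuccinimide, O=C1CCC(=O)N1I
Why: Electrophilic aromatic iodination should take the only free ring position, which is flanked by a hydroxyl and the ether oxygen, much faster than NIS attacks the 1,1-disubstituted alkene.

Step 9
Reactants: 16
Product: 17 7-iodo-5-[(2R)-2-methylbutanoyl]-2-(prop-1-en-2-yl)-2,3-dihydro-1-benzofuran-4,6-diyl diacetate (both C-2 epimers)
Conditions: Ac2O, pyridine, DMAP (5 mol %), CH2Cl2, 0 °C → rt
Reagents that add atoms: acetic anhydride, CC(=O)OC(C)=O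
Why: Acetylation of both phenols removes the acidic protons that would quench the organozinc reagent and caps O4 and O6 for the key step.

Step 10
Reactants: 8; 17
Product: 19 ethyl (2E,5R)-5-{[4,6-bis(acetyloxy)-5-[(2R)-2-methylbutanoyl]-2-(prop-1-en-2-yl)-2,3-dihydro-1-benzofuran-7-yl]methyl}-2,6-dimethylhepta-2,6-dienoate (both C-2 epimers of the dihydrofuran), via alkylzinc iodide 18 (not isolated)
Conditions: 8, Zn dust (TMSCl/BrCH2CH2Br-activated), LiCl, THF, 35 °C; then 17, Pd(OAc)2 (3 mol %), SPhos (6 mol %), THF, rt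
Reagents that add atoms: none
Why: Negishi sp3–sp2 coupling of a primary alkylzinc iodide (which tolerates the enoate) with a hindered aryl iodide is well served by SPhos, oxidative addition to the aryl iodide at room temperature should outrun ionisation of the allylic aryl ether, and the side-chain stereocentre is not at the metal-bearing carbon and is retained (the descriptor changes to R only through the priority rules).

Step 11
Reactants: 19
Product: 21 ethyl (2E,5R)-5-{[5,7-bis(acetyloxy)-2,2-dimethyl-6-[(2R)-2-methylbutanoyl]-2H-chromen-8-yl]methyl}-2,6-dimethylhepta-2,6-dienoate, via dienyl phenol 20 (not isolated)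
Conditions: Pd(PPh3)4 (5 mol %), toluene (0.02 M), 80 °C
Reagents that add atoms: none
Why: Proposed new method: zerovalent palladium ionises the allylic C2–O1 bond of the 2-isopropenyl-dihydrofuran (the para-acyl phenoxide is a good leaving group), the π-allyl complex loses a benzylic C3 hydrogen as palladium hydride to give the palladium-bound (E)-dienyl phenol 20, and re-insertion of the diene into Pd–H with the hydrogen delivered to the terminal CH2 gives the isomeric π-allyl complex spanning CH(Ar)–CH–CMe2, which O1 closes at the tertiary terminus. The closest known reaction types are the palladium-catalysed 1,4-elimination of allylic esters and aryl ethers to 1,3-dienes, the palladium-hydride addition of phenols to 1,3-dienes, and the acid- or heat-induced cyclisation of ortho-(3-methylbuta-1,3-dienyl)phenols to 2,2-dimethylchromenes; the one-pot isomerisation of the five-membered into the six-membered ring has not been described. The pyran closes by a 6-endo allylic etherification (the 4-exo alternative at the benzylic terminus is geometrically excluded), so the ring grows by one carbon, the former isopropenyl carbon. No stereocentre is created, and the C-2 centre of the helper ring is erased, which is why both epimers of 19 should converge on one product. The step needs O1 selectivity and a net forward direction: the acetates on O4 and O6 leave O1 as the only free oxygen that can recapture the allyl unit, and the conjugated, less strained chromene is the thermodynamic sink of the reversible manifold. No external acid is added, so that free palladium hydride does not move the isopropenyl double bond of the side chain.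

Step 12
Reactants: 21
Product: 22 ethyl (2E,5R)-5-{[5,7-dihydroxy-2,2-dimethyl-6-[(2R)-2-methylbutanoyl]-2H-chromen-8-yl]methyl}-2,6-dimethylhepta-2,6-dienoate
Conditions: K2CO3, EtOH, 0 °C → rt
Reagents that add atoms: none
Why: Ethanolysis of the two aryl acetates (ethanol is used so that the ethyl ester cannot be transesterified) frees the phenols needed for the dearomatisation.

Step 13
Reactants: 22; 23 3-methylbut-2-en-1-yl acetate (prenyl acetate)
Product: 24 ethyl (2E,5R)-5-{[(8R)-7-hydroxy-2,2-dimethyl-6-[(2R)-2-methylbutanoyl]-8-(3-methylbut-2-en-1-yl)-5-oxo-5,8-dihydro-2H-chromen-8-yl]methyl}-2,6-dimethylhepta-2,6-dienoate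
Conditions: Pd2(dba)3·CHCl3 (2.5 mol %), DACH-phenyl Trost ligand (7.5 mol %, the antipode that gives (8R)-24), Cs2CO3, toluene, 0 °C → rt
Reagents that add atoms: none
Why: Palladium-catalysed asymmetric allylic dearomatisation (Tsuji–Trost type), in which the caesium phenoxide attacks the prenyl π-allyl complex through C-8 (flanked by two oxygens and, unlike C-4a, not part of the conjugated chromene fusion) at the less hindered CH2 terminus, the chiral pocket of the ligand choosing the face so that C-8 should be formed R (a trial run shows which antipode of the ligand makes this epimer prevail), and the product leaves the cycle as its enolate, which should not re-ionise.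

Step 14
Reactants: 24
Product: 25 (2E,5R)-5-{[(8R)-7-hydroxy-2,2-dimethyl-6-[(2R)-2-methylbutanoyl]-8-(3-methylbut-2-en-1-yl)-5-oxo-5,8-dihydro-2H-chromen-8-yl]methyl}-2,6-dimethylhepta-2,6-dienoic acid
Conditions: LiOH·H2O, THF/H2O, 40 °C, argon; then 1 M HCl to pH 3
Reagents that add atoms: lithium hydroxide, [Li+].[OH-]
Why: Saponification of the E-enoate by hydroxide should be selective because the β-triketone sits as its unreactive enolate under the conditions, and acidification returns the vinylogous acid and the carboxylic acid without touching a stereocentre.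

**Compound list**

1 | (4S)-4-benzyl-1,3-oxazolidin-2-one | O=C1N[C@@H](Cc2ccccc2)CO1 | starting material
2 | 3-methylbut-2-enoyl chloride | CC(C)=CC(=O)Cl | starting material
3 | (4S)-4-benzyl-3-(3-methylbut-2-enoyl)-1,3-oxazolidin-2-one | CC(C)=CC(=O)N1[C@@H](Cc2ccccc2)COC1=O | intermediate
4 | ethyl (2E)-4-bromo-2-methylbut-2-enoate | CCOC(=O)/C(C)=C/CBr | starting material
5 | sodium Z-dienolate of 3 | CC(=C)/C=C(\[O-])N1[C@@H](Cc2ccccc2)COC1=O.[Na+] | intermediate (not isolated)
6 | ethyl (2E,5S)-5-{[(4S)-4-benzyl-2-oxo-1,3-oxazolidin-3-yl]carbonyl}-2,6-dimethylhepta-2,6-dienoate | C=C(C)[C@H](C/C=C(\C)C(=O)OCC)C(=O)N1[C@@H](Cc2ccccc2)COC1=O | intermediate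
7 | ethyl (2E,5S)-5-(hydroxymethyl)-2,6-dimethylhepta-2,6-dienoate | C=C(C)[C@H](C/C=C(\C)C(=O)OCC)CO | intermediate
8 | ethyl (2E,5S)-5-(iodomethyl)-2,6-dimethylhepta-2,6-dienoate | C=C(C)[C@H](C/C=C(\C)C(=O)OCC)CI | intermediate
9 | (2R)-2-methylbutanoic acid | CC[C@@H](C)C(=O)O | starting material
10 | phloroglucinol (benzene-1,3,5-triol) | Oc1cc(O)cc(O)c1 | starting material
11 | (2R)-2-methylbutanoyl chloride | CC[C@@H](C)C(=O)Cl | intermediate (not isolated)
12 | (2R)-2-methyl-1-(2,4,6-trihydroxyphenyl)butan-1-one | CC[C@@H](C)C(=O)c1c(O)cc(O)cc1O | intermediate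
13 | 1-bromo-3-methylbut-2-ene | CC(C)=CCBr | starting material
14 | (2R)-2-methyl-1-[2,4,6-trihydroxy-3-(3-methylbut-2-en-1-yl)phenyl]butan-1-one | CC[C@@H](C)C(=O)c1c(O)cc(O)c(CC=C(C)C)c1O | intermediate
15 | (2R)-1-[4,6-dihydroxy-2-(prop-1-en-2-yl)-2,3-dihydro-1-benzofuran-5-yl]-2-methylbutan-1-one, both C-2 epimers | CC[C@@H](C)C(=O)c1c(O)cc2OC(C(C)=C)Cc2c1O | intermediate
16 | (2R)-1-[4,6-dihydroxy-7-iodo-2-(prop-1-en-2-yl)-2,3-dihydro-1-benzofuran-5-yl]-2-methylbutan-1-one, both C-2 epimers | CC[C@@H](C)C(=O)c1c(O)c(I)c2OC(C(C)=C)Cc2c1O | intermediate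
17 | 7-iodo-5-[(2R)-2-methylbutanoyl]-2-(prop-1-en-2-yl)-2,3-dihydro-1-benzofuran-4,6-diyl diacetate, both C-2 epimers | CC[C@@H](C)C(=O)c1c(OC(C)=O)c(I)c2OC(C(C)=C)Cc2c1OC(C)=O | intermediate
18 | [(2S,4E)-6-ethoxy-5-methyl-6-oxo-2-(prop-1-en-2-yl)hex-4-en-1-yl](iodo)zinc | C=C(C)[C@H](C/C=C(\C)C(=O)OCC)C[Zn]I | intermediate (not isolated)
19 | ethyl (2E,5R)-5-{[4,6-bis(acetyloxy)-5-[(2R)-2-methylbutanoyl]-2-(prop-1-en-2-yl)-2,3-dihydro-1-benzofuran-7-yl]methyl}-2,6-dimethylhepta-2,6-dienoate, both C-2 epimers of the dihydrofuran | C=C(C)[C@H](C/C=C(\C)C(=O)OCC)Cc1c(OC(C)=O)c(C(=O)[C@H](C)CC)c(OC(C)=O)c2CC(C(C)=C)Oc12 | intermediate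
20 | ethyl (2E,5R)-5-{[2,4-bis(acetyloxy)-6-hydroxy-5-[(1E)-3-methylbuta-1,3-dien-1-yl]-3-[(2R)-2-methylbutanoyl]phenyl]methyl}-2,6-dimethylhepta-2,6-dienoate | C=C(C)[C@H](C/C=C(\C)C(=O)OCC)Cc1c(OC(C)=O)c(C(=O)[C@H](C)CC)c(OC(C)=O)c(/C=C/C(C)=C)c1O | intermediate (not isolated)
21 | ethyl (2E,5R)-5-{[5,7-bis(acetyloxy)-2,2-dimethyl-6-[(2R)-2-methylbutanoyl]-2H-chromen-8-yl]methyl}-2,6-dimethylhepta-2,6-dienoate | C=C(C)[C@H](C/C=C(\C)C(=O)OCC)Cc1c(OC(C)=O)c(C(=O)[C@H](C)CC)c(OC(C)=O)c2C=CC(C)(C)Oc12 | intermediate
22 | ethyl (2E,5R)-5-{[5,7-dihydroxy-2,2-dimethyl-6-[(2R)-2-methylbutanoyl]-2H-chromen-8-yl]methyl}-2,6-dimethylhepta-2,6-dienoate | C=C(C)[C@H](C/C=C(\C)C(=O)OCC)Cc1c(O)c(C(=O)[C@H](C)CC)c(O)c2C=CC(C)(C)Oc12 | intermediate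
23 | 3-methylbut-2-en-1-yl acetate | CC(C)=CCOC(C)=O | starting material
24 | ethyl (2E,5R)-5-{[(8R)-7-hydroxy-2,2-dimethyl-6-[(2R)-2-methylbutanoyl]-8-(3-methylbut-2-en-1-yl)-5-oxo-5,8-dihydro-2H-chromen-8-yl]methyl}-2,6-dimethylhepta-2,6-dienoate | C=C(C)[C@H](C/C=C(\C)C(=O)OCC)C[C@]1(CC=C(C)C)C(O)=C(C(=O)[C@H](C)CC)C(=O)C2=C1OC(C)(C)C=C2 | intermediate
25 | (2E,5R)-5-{[(8R)-7-hydroxy-2,2-dimethyl-6-[(2R)-2-methylbutanoyl]-8-(3-methylbut-2-en-1-yl)-5-oxo-5,8-dihydro-2H-chromen-8-yl]methyl}-2,6-dimethylhepta-2,6-dienoic acid | C=C(C)[C@H](C/C=C(\C)C(=O)O)C[C@]1(CC=C(C)C)C(O)=C(C(=O)[C@H](C)CC)C(=O)C2=C1OC(C)(C)C=C2 | target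

**Step count and risks**

Total steps: 14. Longest linear sequence: 10 (steps 5 to 14, from phloroglucinol).

Steps most likely to fail:

1. Step 11, the step that carries the label "Proposed new method:". The ionised allyl unit may simply return to the five-membered ring, the open dienyl phenol may be lost to intermolecular addition, or palladium hydride may move the side-chain double bond. The fallback uses known chemistry and gives up the dihydrofuran: it sets out from 14, which is cyclised oxidatively with DDQ (benzene, reflux) to (2R)-1-(5,7-dihydroxy-2,2-dimethyl-2H-chromen-6-yl)-2-methylbutan-1-one F1, separated from its 8-acyl regioisomer by chromatography. NIS then gives (2R)-1-(5,7-dihydroxy-8-iodo-2,2-dimethyl-2H-chromen-6-yl)-2-methylbutan-1-one F2, acetylation gives 8-iodo-2,2-dimethyl-6-[(2R)-2-methylbutanoyl]-2H-chromene-5,7-diyl diacetate F3, and Negishi coupling of F3 with the zinc reagent 18 under the conditions of step 10 comes back to the route at 21.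

2. Step 13. The process at risk is facial selection at C-8 (the catalyst must override a substrate with no bias of its own), together with O-allylation or attack at the branched allyl terminus. The fallback replaces catalyst control by separation: from 22, classical base-mediated C-prenylation with prenyl bromide 13 (NaOEt, EtOH, −10 °C) should give 24 together with its 8S epimer, ethyl (2E,5R)-5-{[(8S)-7-hydroxy-2,2-dimethyl-6-[(2R)-2-methylbutanoyl]-8-(3-methylbut-2-en-1-yl)-5-oxo-5,8-dihydro-2H-chromen-8-yl]methyl}-2,6-dimethylhepta-2,6-dienoate F4. The two are separated by preparative HPLC, and the route is rejoined at 24.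

3. Step 7. Oxypalladation may close through the chelated ortho-hydroxyl or in the 6-endo sense, and the free triol may be over-oxidised. The fallback builds the same ring by epoxide opening and sets out from 14: mCPBA/NaHCO3 (CH2Cl2, 0 °C) gives (2R)-1-{3-[(3,3-dimethyloxiran-2-yl)methyl]-2,4,6-trihydroxyphenyl}-2-methylbutan-1-one F5, which is not isolated but closed 5-exo with K2CO3/MeOH to (2R)-1-[4,6-dihydroxy-2-(2-hydroxypropan-2-yl)-2,3-dihydro-1-benzofuran-5-yl]-2-methylbutan-1-one F6. NIS gives (2R)-1-[4,6-dihydroxy-2-(2-hydroxypropan-2-yl)-7-iodo-2,3-dihydro-1-benzofuran-5-yl]-2-methylbutan-1-one F7, Ac2O/pyridine gives 2-(2-hydroxypropan-2-yl)-7-iodo-5-[(2R)-2-methylbutanoyl]-2,3-dihydro-1-benzofuran-4,6-diyl diacetate F8, and dehydration of the tertiary alcohol with Burgess reagent (toluene, 50 °C) comes back to the route at 17.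

Further compounds

F1 | step 11 | (2R)-1-(5,7-dihydroxy-2,2-dimethyl-2H-chromen-6-yl)-2-methylbutan-1-one | CC[C@@H](C)C(=O)c1c(O)cc2OC(C)(C)C=Cc2c1O
F2 | step 11 | (2R)-1-(5,7-dihydroxy-8-iodo-2,2-dimethyl-2H-chromen-6-yl)-2-methylbutan-1-one | CC[C@@H](C)C(=O)c1c(O)c(I)c2OC(C)(C)C=Cc2c1O
F3 | step 11 | 8-iodo-2,2-dimethyl-6-[(2R)-2-methylbutanoyl]-2H-chromene-5,7-diyl diacetate | CC[C@@H](C)C(=O)c1c(OC(C)=O)c(I)c2OC(C)(C)C=Cc2c1OC(C)=O
F4 | step 13 | ethyl (2E,5R)-5-{[(8S)-7-hydroxy-2,2-dimethyl-6-[(2R)-2-methylbutanoyl]-8-(3-methylbut-2-en-1-yl)-5-oxo-5,8-dihydro-2H-chromen-8-yl]methyl}-2,6-dimethylhepta-2,6-dienoate | C=C(C)[C@H](C/C=C(\C)C(=O)OCC)C[C@@]1(CC=C(C)C)C(O)=C(C(=O)[C@H](C)CC)C(=O)C2=C1OC(C)(C)C=C2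
F5 | step 7 | (2R)-1-{3-[(3,3-dimethyloxiran-2-yl)methyl]-2,4,6-trihydroxyphenyl}-2-methylbutan-1-one, both epoxide epimers | CC[C@@H](C)C(=O)c1c(O)cc(O)c(CC2OC2(C)C)c1O
F6 | step 7 | (2R)-1-[4,6-dihydroxy-2-(2-hydroxypropan-2-yl)-2,3-dihydro-1-benzofuran-5-yl]-2-methylbutan-1-one, both C-2 epimers | CC[C@@H](C)C(=O)c1c(O)cc2OC(C(C)(C)O)Cc2c1O
F7 | step 7 | (2R)-1-[4,6-dihydroxy-2-(2-hydroxypropan-2-yl)-7-iodo-2,3-dihydro-1-benzofuran-5-yl]-2-methylbutan-1-one, both C-2 epimers | CC[C@@H](C)C(=O)c1c(O)c(I)c2OC(C(C)(C)O)Cc2c1O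
F8 | step 7 | 2-(2-hydroxypropan-2-yl)-7-iodo-5-[(2R)-2-methylbutanoyl]-2,3-dihydro-1-benzofuran-4,6-diyl diacetate, both C-2 epimers | CC[C@@H](C)C(=O)c1c(OC(C)=O)c(I)c2OC(C(C)(C)O)Cc2c1OC(C)=O
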